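Slowness is what I look at first in the autumn flask, charged with D at 0.68 M: between 2.50 h and 20.0 h Z falls from 13.1% to 4.9% of the charge, yet G goes only from 13.0% to 14.2%.

| flask | D | remark | time |
|---|---|---|---|
| autumn | 0.68 M | the very flask that is asked about, followed so far |  |
| summer | 0.46 M | run made earlier |  |
| flask | 0.68 M |  | 50 h |

| run | time / h | G / % | Z / % |
|---|---|---|---|
| autumn | 1.50 | 11.1 | 12.1 |
| autumn | 2.50 | 13.0 | 13.1 |
| autumn | 4.00 | 14.8 | 10.2 |
| autumn | 6.00 | 16.3 | 10.7 |
| autumn | 8.00 | 16.0 | 8.0 |
| autumn | 12.0 | 17.0 | 8.1 |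
| autumn | 20.0 | 14.2 | 4.9 |
| summer | 3.00 | 16.1 | 13.8 |
| summer | 4.00 | 18.2 | 14.5 |
| summer | 6.00 | 22.0 | 12.2 |
| summer | 10.0 | 18.9 | 8.7 |
| summer | 15.0 | 19.2 | 6.9 |
| summer | 25.0 | 15.6 | 8.0 |
| summer | 40.0 | 13.3 | 4.0 |

(standard deviation of a reading: 1 percentage point)

- percentages count the D that a species holds: one L counts as two
- Z is meant together with its J
- solid, in amounts per volume of the solution: J
- what may be going on: D <-> Z; Z <-> G; G <-> D; J <-> Z; 2 D -> L

1. share of G in G plus Z at 2.0 min
2. share of G in G plus Z at 50 h

If Z in the autumn flask simply became G, the two changes should match, but Z loses 8.2 percentage points and G gains 1.2 points. A loss that takes the same fraction of G and of Z leaves their share unchanged, so I follow the share of G in G plus Z and reckon its distance from the late value. Pooling the readings from 20.0 h on in both runs gives a late share of 71.8%. In the autumn run the gap is 24 points at 1.50 h and 5.2 points at 8.00 h. That gives a gap half-time, the time in which the gap halves (a relaxation half-life), of 2.93 h. The summer run, read from 3.00 h to 10.0 h, gives 2.89 h. Run back to 2.0 min, the autumn gap grows to 34 points, so I commit to 37.9% there. At 50 h, 17.1 half-times on, I commit to the late 71.8%.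

The forecast says 42% and 75%, holding that G “must form directly from D in parallel”; at the early time it stands higher than my figure.

The autumn flask gives 30.5% at 2.0 min and 70.0% at 50 h. With the way back from G to Z struck out, its early share is 30.5%. Its gap between those two shares is 40 points, and 8.53 half-times reckon that down to 0.11 points by 25.0 h. The autumn flask then holds G 12.3% and Z 5.16%, a share of 70.4%, which stands 0.5 points above its share at 50 h, so the share has passed its end value and the half-time describes the approach, not this last drift.

    D ⇌ Z (K = 0.840, k = 0.00470 min⁻¹)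
    Z ⇌ G (K = 2.20, k = 0.00340 min⁻¹)
    G ⇌ D (k = 0.00110 min⁻¹)
    J ⇌ Z, rate k4*(cs4 - [Z]) while solid is left; crystals form when [Z] > cs4 (solubility = 0.110 M, k = 0.880 min⁻¹)
    2 D → L (k = 0.0170 M⁻¹ min⁻¹)

For the neighbour flask with D at 1.2 M, I carry the same half-time and the same gap, which gives 30.5% early and, after 17.1 halvings, 70.0%. The computed neighbour gives 30.5% and 70.2%, with Z 2.25% and G 5.30% at the end.

(The earlier runs and the new flask were generated by integration on assumed constants, noise included.)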